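In the cycloheptane ring of the target, C3 and C5 carry the ester oxygens, only the methylene C4 separates them, and quaternary C2 and C6 lie on their outer sides. Deleting C4 leaves a six-membered acyloin ring, closed between two non-enolisable esters on a bicyclo[3.1.1]heptene made by vinylketene [2+2] cycloaddition. One Simmons–Smith methylene transfer to the resulting nor-tricyclic C3=C5 bis(trimethylsilyloxy)alkene forms C3–C4 and C4–C5 together; oxidative cleavage of the shared C3–C5 bond then gives the cycloheptane-1,3-dione, whose carbonyl groups are reduced under reagent control and acylated in turn.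

Key step: step 14

Remarks on the chemistry (assumptions):
- Locants C1–C11 are those of the target, numbered as 2,6,6,9-tetramethyltricyclo[5.4.0.0(2,8)]undecane, and denote the same atoms in every intermediate. Bicyclic compounds 7–19 are named as bicyclo[3.1.1]heptanes; their ring atoms 1, 2, 3, 4, 5, 6, 7 are target atoms C8, C9, C10, C11, C1, C7, C2.
- Commercial methyl geranate is taken as the (2E) isomer; this geometry is lost in step 4 and is not critical.
- The cycloaddition of the achiral vinylketene necessarily gives a racemate. The tricyclic core is almost mirror-symmetric (only the C9–C10–C11 bridge breaks the symmetry), so the antipodes are separated directly at the first chiral compound (step 5). From 8 onward every compound is a single enantiomer.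
- The two stereocentres made in step 14 (C3, C5) are destroyed in step 15, so the face of methylene delivery is immaterial. Compound 23 is drawn as one face isomer, and any material of the other face is carried along with it unseparated.

Route

Step 1
Reactants: 1 methyl (2E)-3,7-dimethylocta-2,6-dienoate (methyl geranate)
Product: 2 methyl (2E,6E)-8-hydroxy-3,7-dimethylocta-2,6-dienoate
Conditions: SeO2 (0.3 equiv), t-BuOOH (3 equiv), salicylic acid (0.1 equiv), CH2Cl2, 0 °C to rt
Reagents that add atoms: tert-butyl hydroperoxide, CC(C)(C)OO; selenium dioxide (oxygen carrier), O=[Se]=O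
Why: Catalytic SeO2 allylic hydroxylation (ene reaction, then [2,3]-sigmatropic shift) attacks only the electron-rich 6,7-alkene and, as is general for trisubstituted alkenes, its (E)-methyl group; this fixes the 6E geometry that later places the C2 methyl group syn to the unsaturated bridge.

Step 2
Reactants: 2 methyl (2E,6E)-8-hydroxy-3,7-dimethylocta-2,6-dienoate
Product: 3 methyl (2E,6E)-8-[(tert-butyldiphenylsilyl)oxy]-3,7-dimethylocta-2,6-dienoate
Conditions: t-BuPh2SiCl, imidazole, DMF, 0 °C to rt
Reagents that add atoms: tert-butyl(chloro)diphenylsilane, CC(C)(C)[Si](Cl)(c1ccccc1)c1ccccc1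
Why: Standard silylation of a primary alcohol; this silyl ether tolerates acid-chloride formation, hot triethylamine and amide bases, and gives the bicyclic ketone a UV handle for step 5.

Step 3
Reactants: 3 methyl (2E,6E)-8-[(tert-butyldiphenylsilyl)oxy]-3,7-dimethylocta-2,6-dienoate
Product: 4 (2E,6E)-8-[(tert-butyldiphenylsilyl)oxy]-3,7-dimethylocta-2,6-dienoic acid
Conditions: LiOH·H2O, THF/MeOH/H2O, 40 °C; then 1 M HCl to pH 3
Reagents that add atoms: lithium hydroxide, [Li+].[OH-]
Why: Saponification of the conjugated methyl ester, which should leave the silyl ether intact under these mild conditions.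

Step 4
Reactants: 4 (2E,6E)-8-[(tert-butyldiphenylsilyl)oxy]-3,7-dimethylocta-2,6-dienoic acid
Product: 7 racemic 7-{[(tert-butyldiphenylsilyl)oxy]methyl}-7-methyl-2-methylidenebicyclo[3.1.1]heptan-6-one (7-methyl syn to the methylidene-bearing bridge), via acid chloride 5 (not isolated), via vinylketene 6 (not isolated)
Conditions: (COCl)2, N,N-dimethylformamide (cat.), CH2Cl2, 0 °C to rt; evaporate; slow addition to Et3N (5 equiv), toluene, 110 °C, 0.01 M
Reagents that add atoms: none
Why: 1,4-Dehydrochlorination of the β,β-disubstituted enoyl chloride (hydrogen taken from the C9 methyl group) gives the vinylketene, which should undergo the known intramolecular crossed [2+2] ketene–alkene cycloaddition to a bicyclo[3.1.1]heptan-6-one; the ketene carbon (C7) bonds to the less substituted alkene carbon (C1), the addition is suprafacial on the (E)-alkene so that the C2 methyl group ends syn to the C9–C11 bridge and the silyloxymethyl group points toward C7, and the product is racemic.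

Step 5
Reactants: 7 racemic 7-{[(tert-butyldiphenylsilyl)oxy]methyl}-7-methyl-2-methylidenebicyclo[3.1.1]heptan-6-one
Product: 8 (1R,5S,7S)-7-{[(tert-butyldiphenylsilyl)oxy]methyl}-7-methyl-2-methylidenebicyclo[3.1.1]heptan-6-one
Conditions: preparative SFC, amylose tris(3,5-dimethylphenylcarbamate) on silica, CO2/i-PrOH, 35 °C
Reagents that add atoms: none
Why: Enantiomer separation by chromatography on a chiral stationary phase; all functional groups lie on the local mirror plane, so a resolving agent attached at C3 or C7 would discriminate poorly, whereas the rigid β,γ-unsaturated ketone with two phenyl groups is a good candidate for direct separation, and the (1R,5S,7S) antipode is to be identified by comparing measured and calculated ECD of the ketone chromophore.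

Step 6
Reactants: 8 (1R,5S,7S)-7-{[(tert-butyldiphenylsilyl)oxy]methyl}-7-methyl-2-methylidenebicyclo[3.1.1]heptan-6-one; 9 triethyl phosphonoacetate
Product: 10 ethyl 2-(7-{[(tert-butyldiphenylsilyl)oxy]methyl}-7-methyl-2-methylidenebicyclo[3.1.1]heptan-6-ylidene)acetate (ring configuration as in 8; E/Z mixture)
Conditions: NaH, THF, 0 °C; then 8, 65 °C
Reagents that add atoms: triethyl phosphonoacetate (9), CCOC(=O)CP(=O)(OCC)OCC
Why: Horner–Wadsworth–Emmons olefination of a strained cyclobutanone that cannot enolise (both α-carbons are bridgeheads); the alkene geometry is inconsequential because C6 becomes C(CH3)2.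

Step 7
Reactants: 10 ethyl 2-(7-{[(tert-butyldiphenylsilyl)oxy]methyl}-7-methyl-2-methylidenebicyclo[3.1.1]heptan-6-ylidene)acetate
Product: 11 ethyl 2-(7-{[(tert-butyldiphenylsilyl)oxy]methyl}-7-methyl-2-methylidenebicyclo[3.1.1]heptan-6-yl)acetate (H on C7 syn to the C9–C11 bridge; acetate arm cis to the silyloxymethyl arm)
Conditions: Cu(OAc)2·H2O (5 mol %), 1,2-bis(diphenylphosphino)benzene (5 mol %), (EtO)2MeSiH (3 equiv), t-BuOH (3 equiv), toluene, rt
Reagents that add atoms: none
Why: Copper hydride-catalysed conjugate reduction of a β,β-disubstituted enoate; the bulky phosphine–copper hydride should reach C7 only from the face syn to the C9–C11 bridge, because the opposite face is blocked by the silyloxymethyl group on C2 that points at C7 across the four-membered ring, so the new C7–H is syn to the bridge and the arm is cis to the C3 arm (kinetic control, no later epimerisation possible).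

Step 8
Reactants: 11 ethyl 2-(7-{[(tert-butyldiphenylsilyl)oxy]methyl}-7-methyl-2-methylidenebicyclo[3.1.1]heptan-6-yl)acetate; 12 iodomethane
Product: 14 ethyl 2-(7-{[(tert-butyldiphenylsilyl)oxy]methyl}-7-methyl-2-methylidenebicyclo[3.1.1]heptan-6-yl)-2-methylpropanoate, via monomethyl ester 13 (not isolated)
Conditions: LiN(i-Pr)2, THF, −78 °C; MeI, −78 to 0 °C; then LiN(i-Pr)2, −78 °C; MeI, DMPU, −78 °C to rt
Reagents that add atoms: iodomethane (12), CI
Why: Two successive ester-enolate alkylations build the quaternary C6; no other acidic C–H is present and the transient C6 stereocentre of 13 disappears.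

Step 9
Reactants: 14 ethyl 2-(7-{[(tert-butyldiphenylsilyl)oxy]methyl}-7-methyl-2-methylidenebicyclo[3.1.1]heptan-6-yl)-2-methylpropanoate
Product: 15 ethyl 2-[7-(hydroxymethyl)-7-methyl-2-methylidenebicyclo[3.1.1]heptan-6-yl]-2-methylpropanoate
Conditions: Bu4NF, AcOH, THF, rt
Reagents that add atoms: none
Why: Fluoride cleavage of the silyl ether, buffered with acetic acid so that no free alkoxide is present to lactonise onto the nearby C5 ester.

Step 10
Reactants: 15 ethyl 2-[7-(hydroxymethyl)-7-methyl-2-methylidenebicyclo[3.1.1]heptan-6-yl]-2-methylpropanoate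
Product: 17 6-(1-ethoxy-2-methyl-1-oxopropan-2-yl)-7-methyl-2-methylidenebicyclo[3.1.1]heptane-7-carboxylic acid, via aldehyde 16 (not isolated)
Conditions: 2,2,6,6-tetramethylpiperidin-1-oxyl (cat.), PhI(OAc)2, CH2Cl2, rt; then NaClO2, NaH2PO4, 2-methyl-2-butene, t-BuOH/H2O, rt
Reagents that add atoms: sodium chlorite, [Na+].[O-]Cl=O
Why: Nitroxyl-catalysed oxidation to the neopentyl aldehyde followed by Pinnick oxidation; 2-methyl-2-butene scavenges HOCl and protects the exocyclic alkene, and the quaternary C2 cannot epimerise.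

Step 11
Reactants: 17 6-(1-ethoxy-2-methyl-1-oxopropan-2-yl)-7-methyl-2-methylidenebicyclo[3.1.1]heptane-7-carboxylic acid; 12 iodomethane
Product: 18 methyl 6-(1-ethoxy-2-methyl-1-oxopropan-2-yl)-7-methyl-2-methylidenebicyclo[3.1.1]heptane-7-carboxylate
Conditions: K2CO3, MeI, DMF, rt
Reagents that add atoms: iodomethane (12), CI
Why: O-Alkylation of the carboxylate (SN2 at iodomethane) avoids attack at the hindered carbonyl carbon and supplies the second ester for the acyloin closure.

Step 12
Reactants: 18 methyl 6-(1-ethoxy-2-methyl-1-oxopropan-2-yl)-7-methyl-2-methylidenebicyclo[3.1.1]heptane-7-carboxylate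
Product: 19 methyl 6-(1-ethoxy-2-methyl-1-oxopropan-2-yl)-2,7-dimethylbicyclo[3.1.1]hept-2-ene-7-carboxylate (C9=C10 alkene)
Conditions: liquid SO2, CH2Cl2, 2,6-di-tert-butyl-4-methylphenol (cat.), sealed tube, rt
Reagents that add atoms: none
Why: Thermodynamically driven exocyclic-to-endocyclic alkene isomerisation by a reversible SO2 ene reaction, 1,3-shift of the allylic sulfinic acid and retro-ene loss of SO2 (the reaction type that converts β-pinene into α-pinene without skeletal rearrangement); the hydrogen can only come from C10 because C8 is a bridgehead, and the esters are inert.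

Step 13
Reactants: 19 methyl 6-(1-ethoxy-2-methyl-1-oxopropan-2-yl)-2,7-dimethylbicyclo[3.1.1]hept-2-ene-7-carboxylate; 20 chlorotrimethylsilane
Product: 21 nor-tricyclic 3,5-bis(trimethylsilyloxy)alkene (C3=C5, no C4; C2, C6, C6, C9 methyl groups; C9=C10 alkene)
Conditions: Na (dispersion, 4.4 equiv), Me3SiCl (5 equiv), toluene, 110 °C
Reagents that add atoms: chlorotrimethylsilane (20), C[Si](C)(C)Cl
Why: Acyloin condensation with in situ silylation; both esters lack α-hydrogens so no Dieckmann path exists, the two arms are held cis across the cyclobutane so the six-membered ring should close readily, the enediolate is trapped as the bis-silyl ether, and the isolated alkene is inert to sodium.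

Step 14
Reactants: 21 nor-tricyclic 3,5-bis(trimethylsilyloxy)alkene; 22 diiodomethane
Product: 23 3,5-bis(trimethylsilyloxy) cyclopropane-fused tetracycle (drawn with C4 bridging C3 and C5 on the face turned toward C8)
Conditions: Et2Zn (1.5 equiv), CH2I2 (1.6 equiv), toluene, 0 °C to rt; pyridine, then aq. NaHCO3
Reagents that add atoms: diiodomethane (22), ICI
Why: The carbenoid EtZnCH2I, formed from Et2Zn and CH2I2, delivers CH2 to the C3=C5 double bond in a concerted, syn-stereospecific [2+1] Simmons–Smith transfer through a butterfly-type transition state, so C3–C4 and C4–C5 form together. The closest known reaction type is the cyclopropanation of acyloin-derived 1,2-bis(trimethylsilyloxy)cycloalkenes, the first half of the established one-carbon ring expansion to cycloalkane-1,3-diones. The three-membered ring closes in this single event (both bonds to the same alkene face, no stepwise exo or endo closure) and is necessarily cis-fused to the six-membered ring. C3 and C5 are set as a pair by the suprafacial addition; the face is governed only by the remote difference between C11H2 beneath C1 and the methyl-bearing C9 beneath C8, because C1–H and C8–H flank the two faces alike, so no useful bias is expected and none is needed: 23 is drawn with C4 on the C8 face, and material formed by delivery to the C1 face would be its C3,C5-epimer, carried forward unseparated since both centres become carbonyl carbons in step 15. The selectivity that matters is chemoselectivity over the C9=C10 alkene, secured by the far higher nucleophilicity of the tetrasubstituted bis-silyloxy alkene toward the electrophilic carbenoid, by the trisubstituted, hindered nature of C9=C10 (one face lies under the C2 methyl group) and by the small excess of reagent; no regiochemical question arises because C2 and C6 are quaternary.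

Step 15
Reactants: 23 3,5-bis(trimethylsilyloxy) cyclopropane-fused tetracycle (used as obtained in step 14)
Product: 24 2,6,6,9-tetramethyltricyclo[5.4.0.0(2,8)]undec-9-ene-3,5-dione
Conditions: FeCl3 (2.2 equiv), pyridine (1 equiv), DMF, 0 °C to rt; then cold 1 M HCl
Reagents that add atoms: none
Why: FeCl3 takes one electron from the siloxycyclopropane, the shared C3–C5 bond breaks to leave the C3 carbonyl and a tertiary α-silyloxy radical at C5, and a second FeCl3 oxidises that radical to the C5 carbonyl with loss of both silyl groups (the known ring expansion of 1,2-bis(silyloxy)bicyclo[n.1.0]alkanes to cycloalkane-1,3-diones); the configuration at C3 and C5 is erased, so material from either face of methylene delivery converges on 24, and pyridine buffers the acid-sensitive pinene-type alkene.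

Step 16
Reactants: 24 2,6,6,9-tetramethyltricyclo[5.4.0.0(2,8)]undec-9-ene-3,5-dione
Product: 25 (3R)-3-hydroxy-2,6,6,9-tetramethyltricyclo[5.4.0.0(2,8)]undec-9-en-5-one
Conditions: (S)-1-methyl-3,3-diphenyltetrahydro-1H,3H-pyrrolo[1,2-c][1,3,2]oxazaborole ((S)-Me-CBS, 0.3 equiv), catecholborane (1.1 equiv), toluene, −78 °C; MeOH, then pH 7 buffer
Reagents that add atoms: none
Why: Corey–Bakshi–Shibata reduction; the catalyst distinguishes the quaternary carbon (large) from C4H2 (small), and the (S)-catalyst gives the (R)-carbinol as it does with tert-alkyl methyl ketones, placing the C3 oxygen on the ring face turned toward C1 (reagent control, needed because the core is almost mirror-symmetric); C3=O, flanked only by C1–H and C8–H of the tied-back cyclobutane, should react before C5=O, which is flanked by the two free methyl groups on C6, and catecholborane at −78 °C does not hydroborate C9=C10.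

Step 17
Reactants: 25 (3R)-3-hydroxy-2,6,6,9-tetramethyltricyclo[5.4.0.0(2,8)]undec-9-en-5-one; 26 3-methylbut-2-enoyl chloride
Product: 27 (3R)-2,6,6,9-tetramethyl-5-oxotricyclo[5.4.0.0(2,8)]undec-9-en-3-yl 3-methylbut-2-enoate
Conditions: pyridine, 4-(dimethylamino)pyridine (0.1 equiv), CH2Cl2, 0 °C
Reagents that add atoms: 3-methylbut-2-enoyl chloride (26), CC(C)=CC(=O)Cl
Why: Acylation of the secondary alcohol with the acid chloride under weakly basic, cold conditions, chosen to limit deconjugation of the senecioyl group through its vinylketene and β-elimination of the β-acyloxy ketone.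

Step 18
Reactants: 27 (3R)-2,6,6,9-tetramethyl-5-oxotricyclo[5.4.0.0(2,8)]undec-9-en-3-yl 3-methylbut-2-enoate
Product: 28 (3R,5R)-5-hydroxy-2,6,6,9-tetramethyltricyclo[5.4.0.0(2,8)]undec-9-en-3-yl 3-methylbut-2-enoate
Conditions: (S)-1-methyl-3,3-diphenyltetrahydro-1H,3H-pyrrolo[1,2-c][1,3,2]oxazaborole ((S)-Me-CBS, 1 equiv), catecholborane (2 equiv), toluene, −40 to −20 °C; MeOH, then pH 7 buffer
Reagents that add atoms: none
Why: Second Corey–Bakshi–Shibata reduction with the same (S)-catalyst (C6 large, C4H2 small) should give the (5R)-alcohol, with the C5 oxygen on the face turned toward C8 and hence the trans-3,5-dioxygenated ring by reagent control; the conjugated ester and both alkenes are inert to catecholborane at this temperature.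

Step 19
Reactants: 28 (3R,5R)-5-hydroxy-2,6,6,9-tetramethyltricyclo[5.4.0.0(2,8)]undec-9-en-3-yl 3-methylbut-2-enoate; 29 3-methylbutanoyl chloride
Product: 30 (3R,5R)-5-(3-methylbutanoyloxy)-2,6,6,9-tetramethyltricyclo[5.4.0.0(2,8)]undec-9-en-3-yl 3-methylbut-2-enoate
Conditions: pyridine, 4-(dimethylamino)pyridine (1 equiv), CH2Cl2, 0 to 40 °C
Reagents that add atoms: 3-methylbutanoyl chloride (29), CC(C)CC(=O)Cl
Why: Acylpyridinium-mediated esterification of the hindered neopentyl-type alcohol; the hindered C3 ester should neither migrate nor cleave under these conditions.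

Step 20
Reactants: 30 (3R,5R)-5-(3-methylbutanoyloxy)-2,6,6,9-tetramethyltricyclo[5.4.0.0(2,8)]undec-9-en-3-yl 3-methylbut-2-enoate
Product: 31 (1R,2R,3R,5R,7S,8R)-5-(3-methylbutanoyloxy)-2,6,6,9-tetramethyl-11-oxotricyclo[5.4.0.0(2,8)]undec-9-en-3-yl 3-methylbut-2-enoate (target)
Conditions: Rh2(cap)4 (cap = caprolactamate, 1 mol %), t-BuOOH (5 equiv), K2CO3 (0.5 equiv), CH2Cl2, rt
Reagents that add atoms: tert-butyl hydroperoxide, CC(C)(C)OO
Why: Radical allylic oxidation (tert-butylperoxyl chain) of the trisubstituted alkene at its only secondary allylic position C11, the α-pinene-to-verbenone pattern, gives the conjugated enone directly; the electron-poor senecioate alkene and the C–H bonds next to ester oxygen are deactivated toward the electrophilic oxygen radical, and C8 is a bridgehead.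

Compound list

1 | methyl (2E)-3,7-dimethylocta-2,6-dienoate | COC(=O)/C=C(\C)CCC=C(C)C | starting material
2 | methyl (2E,6E)-8-hydroxy-3,7-dimethylocta-2,6-dienoate | COC(=O)/C=C(\C)CC/C=C(\C)CO | intermediate
3 | methyl (2E,6E)-8-[(tert-butyldiphenylsilyl)oxy]-3,7-dimethylocta-2,6-dienoate | COC(=O)/C=C(\C)CC/C=C(\C)CO[Si](c1ccccc1)(c1ccccc1)C(C)(C)C | intermediate
4 | (2E,6E)-8-[(tert-butyldiphenylsilyl)oxy]-3,7-dimethylocta-2,6-dienoic acid | OC(=O)/C=C(\C)CC/C=C(\C)CO[Si](c1ccccc1)(c1ccccc1)C(C)(C)C | intermediate
5 | acid chloride of 4 | ClC(=O)/C=C(\C)CC/C=C(\C)CO[Si](c1ccccc1)(c1ccccc1)C(C)(C)C | intermediate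
6 | (6E)-8-[(tert-butyldiphenylsilyl)oxy]-7-methyl-3-methylideneocta-1,6-dien-1-one (vinylketene) | O=C=CC(=C)CC/C=C(\C)CO[Si](c1ccccc1)(c1ccccc1)C(C)(C)C | intermediate
7 | racemic 7-{[(tert-butyldiphenylsilyl)oxy]methyl}-7-methyl-2-methylidenebicyclo[3.1.1]heptan-6-one (both enantiomers) | O=C1[C@H]2CCC(=C)[C@@H]1[C@]2(CO[Si](c3ccccc3)(c3ccccc3)C(C)(C)C)C.O=C1[C@@H]2CCC(=C)[C@H]1[C@@]2(CO[Si](c3ccccc3)(c3ccccc3)C(C)(C)C)C | intermediate
8 | (1R,5S,7S)-7-{[(tert-butyldiphenylsilyl)oxy]methyl}-7-methyl-2-methylidenebicyclo[3.1.1]heptan-6-one | O=C1[C@H]2CCC(=C)[C@@H]1[C@]2(CO[Si](c3ccccc3)(c3ccccc3)C(C)(C)C)C | intermediate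
9 | triethyl phosphonoacetate | CCOC(=O)CP(=O)(OCC)OCC | starting material
10 | ethyl 2-(7-{[(tert-butyldiphenylsilyl)oxy]methyl}-7-methyl-2-methylidenebicyclo[3.1.1]heptan-6-ylidene)acetate (E/Z mixture) | CCOC(=O)C=C1[C@H]2CCC(=C)[C@@H]1[C@]2(CO[Si](c3ccccc3)(c3ccccc3)C(C)(C)C)C | intermediate
11 | ethyl 2-(7-{[(tert-butyldiphenylsilyl)oxy]methyl}-7-methyl-2-methylidenebicyclo[3.1.1]heptan-6-yl)acetate | CCOC(=O)C[C@@H]1[C@H]2CCC(=C)[C@@H]1[C@]2(CO[Si](c3ccccc3)(c3ccccc3)C(C)(C)C)C | intermediate
12 | iodomethane | CI | starting material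
13 | ethyl 2-(7-{[(tert-butyldiphenylsilyl)oxy]methyl}-7-methyl-2-methylidenebicyclo[3.1.1]heptan-6-yl)propanoate (both side-chain epimers) | CCOC(=O)C(C)[C@@H]1[C@H]2CCC(=C)[C@@H]1[C@]2(CO[Si](c3ccccc3)(c3ccccc3)C(C)(C)C)C | intermediate
14 | ethyl 2-(7-{[(tert-butyldiphenylsilyl)oxy]methyl}-7-methyl-2-methylidenebicyclo[3.1.1]heptan-6-yl)-2-methylpropanoate | CCOC(=O)C(C)(C)[C@@H]1[C@H]2CCC(=C)[C@@H]1[C@]2(CO[Si](c3ccccc3)(c3ccccc3)C(C)(C)C)C | intermediate
15 | ethyl 2-[7-(hydroxymethyl)-7-methyl-2-methylidenebicyclo[3.1.1]heptan-6-yl]-2-methylpropanoate | CCOC(=O)C(C)(C)[C@@H]1[C@H]2CCC(=C)[C@@H]1[C@]2(CO)C | intermediate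
16 | ethyl 2-(7-formyl-7-methyl-2-methylidenebicyclo[3.1.1]heptan-6-yl)-2-methylpropanoate | CCOC(=O)C(C)(C)[C@@H]1[C@H]2CCC(=C)[C@@H]1[C@]2(C=O)C | intermediate
17 | 6-(1-ethoxy-2-methyl-1-oxopropan-2-yl)-7-methyl-2-methylidenebicyclo[3.1.1]heptane-7-carboxylic acid | CCOC(=O)C(C)(C)[C@@H]1[C@H]2CCC(=C)[C@@H]1[C@]2(C(=O)O)C | intermediate
18 | methyl 6-(1-ethoxy-2-methyl-1-oxopropan-2-yl)-7-methyl-2-methylidenebicyclo[3.1.1]heptane-7-carboxylate | CCOC(=O)C(C)(C)[C@@H]1[C@H]2CCC(=C)[C@@H]1[C@]2(C(=O)OC)C | intermediate
19 | methyl 6-(1-ethoxy-2-methyl-1-oxopropan-2-yl)-2,7-dimethylbicyclo[3.1.1]hept-2-ene-7-carboxylate | CCOC(=O)C(C)(C)[C@@H]1[C@H]2CC=C(C)[C@@H]1[C@]2(C(=O)OC)C | intermediate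
20 | chlorotrimethylsilane | C[Si](C)(C)Cl | starting material
21 | nor-tricyclic 3,5-bis(trimethylsilyloxy)alkene (C3 bonded to C5) | C[Si](C)(C)OC1=C(O[Si](C)(C)C)C(C)(C)[C@@H]2[C@H]3CC=C(C)[C@@H]2[C@]31C | intermediate
22 | diiodomethane | ICI | starting material
23 | 3,5-bis(trimethylsilyloxy) cyclopropane-fused tetracycle (drawn with C4 on the face of C8; material of the other face, if formed, is its C3,C5-epimer and is carried along) | C[Si](C)(C)O[C@]12C[C@@]1(O[Si](C)(C)C)C(C)(C)[C@@H]3[C@H]4CC=C(C)[C@@H]3[C@]42C | intermediate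
24 | 2,6,6,9-tetramethyltricyclo[5.4.0.0(2,8)]undec-9-ene-3,5-dione | O=C1CC(=O)C(C)(C)[C@@H]2[C@H]3CC=C(C)[C@@H]2[C@]31C | intermediate
25 | (3R)-3-hydroxy-2,6,6,9-tetramethyltricyclo[5.4.0.0(2,8)]undec-9-en-5-one | O[C@@H]1CC(=O)C(C)(C)[C@@H]2[C@H]3CC=C(C)[C@@H]2[C@]31C | intermediate
26 | 3-methylbut-2-enoyl chloride | CC(C)=CC(=O)Cl | starting material
27 | (3R)-2,6,6,9-tetramethyl-5-oxotricyclo[5.4.0.0(2,8)]undec-9-en-3-yl 3-methylbut-2-enoate | CC(C)=CC(=O)O[C@@H]1CC(=O)C(C)(C)[C@@H]2[C@H]3CC=C(C)[C@@H]2[C@]31C | intermediate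
28 | (3R,5R)-5-hydroxy-2,6,6,9-tetramethyltricyclo[5.4.0.0(2,8)]undec-9-en-3-yl 3-methylbut-2-enoate | CC(C)=CC(=O)O[C@@H]1C[C@@H](O)C(C)(C)[C@@H]2[C@H]3CC=C(C)[C@@H]2[C@]31C | intermediate
29 | 3-methylbutanoyl chloride | CC(C)CC(=O)Cl | starting material
30 | (3R,5R)-5-(3-methylbutanoyloxy)-2,6,6,9-tetramethyltricyclo[5.4.0.0(2,8)]undec-9-en-3-yl 3-methylbut-2-enoate | CC(C)=CC(=O)O[C@@H]1C[C@@H](OC(=O)CC(C)C)C(C)(C)[C@@H]2[C@H]3CC=C(C)[C@@H]2[C@]31C | intermediate
31 | (1R,2R,3R,5R,7S,8R)-5-(3-methylbutanoyloxy)-2,6,6,9-tetramethyl-11-oxotricyclo[5.4.0.0(2,8)]undec-9-en-3-yl 3-methylbut-2-enoate | CC(C)=CC(=O)O[C@@H]1C[C@@H](OC(=O)CC(C)C)C(C)(C)[C@@H]2[C@H]3C(=O)C=C(C)[C@@H]2[C@]31C | target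

Totals

Total step count: 20. Longest linear sequence: 20 steps (1 to 31).

Steps most likely to fail

Step 16. The two carbonyl groups may not be told apart well enough, so that the first reduction gives both mono-alcohols and some diol. Fallback: the route is run in both acylation orders. It sets out from 24: the reduction is stopped at the mono-alcohol stage and the constitutional isomers are separated by chromatography. Compound 25 goes on as planned. The isomer reduced at C5, (5R)-5-hydroxy-2,6,6,9-tetramethyltricyclo[5.4.0.0(2,8)]undec-9-en-3-one F1, is acylated first with 3-methylbutanoyl chloride to the keto isovalerate F2. F2 is reduced at C3 with the same (S)-catalyst and catecholborane to the (3R)-alcohol F3, which is esterified with 3-methylbut-2-enoyl chloride. Both branches come back to the route at 30, so site selectivity in the reduction is replaced by a separation.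

Step 7. Hydride may be delivered to C7 from the wrong face, or the hindered β-carbon may not turn over, which would leave the two arms trans and make the acyloin closure impossible. Fallback: the C6–C7 bond is formed intramolecularly so that the ring, not the reagent, fixes C7. It sets out from 8: desilylation (Bu4NF, AcOH) gives the hydroxy ketone F4, and 2-bromo-2-methylpropanoyl bromide with pyridine gives the bromoisobutyrate F5. SmI2 (THF, −78 °C) then effects an intramolecular Reformatsky addition; the samarium enolate can reach the C7 carbonyl only from the side of its own tether, giving the seven-membered hydroxy lactone F6 with C6 already quaternary and cis to C3. The tertiary alcohol is converted into its methyl oxalate F7 (methyl chlorooxoacetate, pyridine) and removed with Bu3SnH and azobisisobutyronitrile in toluene at 110 °C to give the deoxygenated lactone F8, in which the tether again forces the C7 hydrogen to the face of the C9–C11 bridge. KOH in aqueous ethanol opens F8 to the hydroxy acid F9; oxidation as in step 10 gives the diacid F10, MeI with K2CO3 gives the dimethyl ester F11, isomerisation as in step 12 gives the endocyclic dimethyl ester F12, and the acyloin conditions of step 13 bring it back to the route at 21.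

Step 4. The vinylketene may oligomerise faster than it cyclises, because the alkene is deactivated by the allylic silyloxy group, or the γ-deprotonation may occur at C10 instead of the methyl group. Fallback: the ketene is made by ordinary α-dehydrochlorination at low temperature and the cycloaddition is promoted by a Lewis acid. It sets out from 4: the dianion (LiN(i-Pr)2, 2.2 equiv, THF, −78 °C) is protonated kinetically at the α-carbon to give the deconjugated acid (6E)-8-[(tert-butyldiphenylsilyl)oxy]-7-methyl-3-methylideneoct-6-enoic acid F13. Oxalyl chloride gives its acid chloride F14. Et3N at −78 to 0 °C gives the same vinylketene 6, and EtAlCl2 (2.5 equiv, CH2Cl2, −78 °C) activates the ketene toward the alkene. The sequence comes back to the route at 7.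

Further compounds

F1 | step 16 | (5R)-5-hydroxy-2,6,6,9-tetramethyltricyclo[5.4.0.0(2,8)]undec-9-en-3-one | O=C1C[C@@H](O)C(C)(C)[C@@H]2[C@H]3CC=C(C)[C@@H]2[C@]31C
F2 | step 16 | (5R)-2,6,6,9-tetramethyl-3-oxotricyclo[5.4.0.0(2,8)]undec-9-en-5-yl 3-methylbutanoate | O=C1C[C@@H](OC(=O)CC(C)C)C(C)(C)[C@@H]2[C@H]3CC=C(C)[C@@H]2[C@]31C
F3 | step 16 | (3R,5R)-3-hydroxy-2,6,6,9-tetramethyltricyclo[5.4.0.0(2,8)]undec-9-en-5-yl 3-methylbutanoate | O[C@@H]1C[C@@H](OC(=O)CC(C)C)C(C)(C)[C@@H]2[C@H]3CC=C(C)[C@@H]2[C@]31C
F4 | step 7 | 7-(hydroxymethyl)-7-methyl-2-methylidenebicyclo[3.1.1]heptan-6-one (ring configuration as in 8) | O=C1[C@H]2CCC(=C)[C@@H]1[C@]2(CO)C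
F5 | step 7 | (7-methyl-2-methylidene-6-oxobicyclo[3.1.1]heptan-7-yl)methyl 2-bromo-2-methylpropanoate | O=C1[C@H]2CCC(=C)[C@@H]1[C@]2(COC(=O)C(C)(C)Br)C
F6 | step 7 | hydroxy lactone (4-oxa analogue of the target ring: C7–OH, C6 gem-dimethyl, C5 lactone carbonyl, ring oxygen, C3H2) | C1OC(=O)C(C)(C)[C@]2(O)[C@H]3CCC(=C)[C@@H]2[C@]31C
F7 | step 7 | methyl oxalate of F6 | C1OC(=O)C(C)(C)[C@]2(OC(=O)C(=O)OC)[C@H]3CCC(=C)[C@@H]2[C@]31C
F8 | step 7 | deoxygenated lactone (C7–H syn to the C9–C11 bridge) | C1OC(=O)C(C)(C)[C@@H]2[C@H]3CCC(=C)[C@@H]2[C@]31C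
F9 | step 7 | 2-[7-(hydroxymethyl)-7-methyl-2-methylidenebicyclo[3.1.1]heptan-6-yl]-2-methylpropanoic acid | OC(=O)C(C)(C)[C@@H]1[C@H]2CCC(=C)[C@@H]1[C@]2(CO)C
F10 | step 7 | 6-(2-carboxypropan-2-yl)-7-methyl-2-methylidenebicyclo[3.1.1]heptane-7-carboxylic acid | OC(=O)C(C)(C)[C@@H]1[C@H]2CCC(=C)[C@@H]1[C@]2(C(=O)O)C
F11 | step 7 | methyl 6-(1-methoxy-2-methyl-1-oxopropan-2-yl)-7-methyl-2-methylidenebicyclo[3.1.1]heptane-7-carboxylate | COC(=O)C(C)(C)[C@@H]1[C@H]2CCC(=C)[C@@H]1[C@]2(C(=O)OC)C
F12 | step 7 | methyl 6-(1-methoxy-2-methyl-1-oxopropan-2-yl)-2,7-dimethylbicyclo[3.1.1]hept-2-ene-7-carboxylate | COC(=O)C(C)(C)[C@@H]1[C@H]2CC=C(C)[C@@H]1[C@]2(C(=O)OC)C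
F13 | step 4 | (6E)-8-[(tert-butyldiphenylsilyl)oxy]-7-methyl-3-methylideneoct-6-enoic acid | OC(=O)CC(=C)CC/C=C(\C)CO[Si](c1ccccc1)(c1ccccc1)C(C)(C)C
F14 | step 4 | acid chloride of F13 | ClC(=O)CC(=C)CC/C=C(\C)CO[Si](c1ccccc1)(c1ccccc1)C(C)(C)C
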